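| setting | gamma | theta | maple | alder |
|---|---|---|---|---|
| substrate | 0.020 M | 0.020 M | 0.020 M | 0.020 M |
| gas phase | 1.7 mM (held) | 1.7 mM (held) | 1.7 mM (held) | 1.7 mM (held) |
| protic impurity | 1.3 mM | 5.8 mM | 1.00 mM | 4.00 mM |
| temperature | 65 °C | 76 °C | 70 °C | 70 °C |
| remark | run made earlier | run made earlier |  |  |
| time |  |  | 10 d | 20 d |

- gamma (time / d: target / %, side product / %): 1.25: 46.1, 20.4; 3.00: 62.9, 32.2; 4.00: 65.7, 32.1; 6.00: 66.2, 32.3; 8.00: 67.3, 34.2; 10.0: 67.8, 31.8
- theta (time / d: target / %, side product / %): 0.500: 36.8, 30.2; 1.67: 54.8, 45.6; 3.00: 53.5, 45.6; 4.00: 54.5, 44.4; 6.00: 54.5, 45.8; 8.00: 53.7, 45.4; 10.0: 51.8, 45.1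

(each reading ± 1 percentage point)

* the winner by share of target in all that became target or side product; "neither" if no more than 2 percentage points parts them (maple / alder / neither)
* share of target in all that became target or side product, maple
* share of target in all that became target or side product, alder

- the numbers in the tables scatter by 1 percentage point (one standard deviation)
- at the start none of the gas phase is in solution
- the share counts what is present at the end, not what went on to other products

1. I read gamma from 4.00 d and theta from 1.67 d, where the curves had gone flat. There the quotient target over side product (the selectivity factor, S) stood at 2.05 in gamma and 1.19 in theta. Maple's time is longer than gamma's flat start, so I reckoned with S, not with speed.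

2. I turned the question round. Maple and alder share their temperature and differ in c(protic impurity) and time, so a winner needs S to move with one of these.

3. First I supposed that S follows temperature and ignores c(protic impurity). The two runs then give the side route's excess heat-sensitivity, E = R ln(S gamma / S theta) / (1/T gamma − 1/T theta) = 48.6 kJ/mol. Carried to 70 °C, it gave S = 1.59, a share of 61.4% for both flasks.

4. Now the opposite: if S fell as c(protic impurity) to a power n, a gap of 2 percentage points at that share needs n of just 0.0609, over a charge ratio of 4.00. Gamma and theta changed impurity and temperature together, so the readings leave n open. I committed to n = 0, the plainest case, and so to neither.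

5. The forecast differed from my reckoning. It said maple, with 72% (67% to 79%) for maple and 56% (51% to 60%) for alder, holding that “the order is probably near 0.5, though order and temperature are confounded”.

6. The flasks gave neither: maple 61.3%, alder 60.8%.

    substrate + dissolved gas → target (k = 21.0 /M/h, Ea = 64.0 kJ/mol)
    gas phase ⇌ dissolved gas, rate k2*(csat - [dissolved gas]) (kL = 28.0 /h)
    dissolved gas + protic impurity → quenched reagent (k = 26.0 /M/h, Ea = 60.0 kJ/mol)
    target → over-reaction product (k = 7.20 × 10⁻⁵ /h, Ea = 129 kJ/mol)
    substrate → side product (k = 0.0220 /h, Ea = 109 kJ/mol)
    (constants at 70 °C)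

Maple's 61.3% is S = 1.58, beside the 1.59 I had from E, and it lies below the forecast's low end. Maple with alder's impurity charge gave 61.2%. I then carried E to a neighbouring flask, like maple but at 85 °C: gamma's S became 0.779, a share of 43.8%. At 10.0 d that flask held 40.2% target and 55.1% side product, a share of 42.2%.

The data are simulated for an exercise; scatter was added.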